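(Readings and results are simulated for an exercise, and the scatter is random.)

Count what the reagent can pay for before you ask how fast a flask runs. You have two earlier runs, and four flasks to judge at the end of their time. I assume that reagent turns substrate into a mono adduct, and that a second reagent turns mono adduct into bis adduct.

all flasks: substrate 0.50 M

| flask | reagent | temperature | remark | time |
|---|---|---|---|---|
| blue | 0.30 M | 21 °C | run made earlier |  |
| teal | 0.45 M | 46 °C | run made earlier |  |
| dusk | 0.600 M | 25 °C |  | 8.0 min |
| noon | 0.600 M | 10 °C |  | 8.0 min |
| midnight | 0.600 M | 55 °C |  | 8.0 min |
| spring | 0.600 M | 40 °C |  | 8.0 min |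

| run | time / min | bis adduct / % | substrate / % |
|---|---|---|---|
| blue | 0.667 | 0.1 | 76.7 |
| blue | 2.00 | 0.3 | 58.3 |
| blue | 4.00 | 2.7 | 44.8 |
| blue | 6.00 | 3.8 | 36.3 |
| blue | 8.00 | 2.5 | 34.2 |
| teal | 0.250 | 0 | 59.3 |
| teal | 0.667 | 3.0 | 34.7 |
| teal | 1.33 | 8.3 | 19.7 |
| teal | 2.00 | 10.9 | 10.8 |
| teal | 3.00 | 10.4 | 6.9 |

(standard deviation of a reading: 1 percentage point)



* the flask with the highest amount of bis adduct, in percent of the substrate charged ("all alike" if they lie within 1.5 percentage points) (dusk / noon / midnight / spring / all alike)
* final bis adduct, as a percentage of the substrate charged, in dusk
* final bis adduct, as a percentage of the substrate charged, in noon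
* final bis adduct, as a percentage of the substrate charged, in midnight
* final bis adduct, as a percentage of the substrate charged, in spring

Build the flask up one step at a time. With the first step by itself, substrate becomes mono adduct and you get no bis adduct. Add the second step, and each bis adduct costs one more reagent. The four flasks hold 0.600 M reagent on 0.50 M substrate, so the surplus allows 20.0% bis adduct once the substrate is gone.

Now the rest, which you read from the runs. Take the reagent the readings seem to have used, substrate lost plus bis adduct, and divide it by the reagent charged. The ratio climbs along a run, blue's from 0.390 at 0.667 min, so take it at the last reading of each run. I call this late ratio the stretch. Blue's last reading gives 1.14 and teal's gives 1.15, both readings with the scatter of their numbers. Each is above one, so some substrate seems to leave without paying reagent. Multiply the reagent by teal's stretch, take away the substrate, and you reach 38.0%, the reagent ceiling: the bis adduct these charges can pay for once the substrate is gone, if the stretch stays at teal's value. That is more than the plain surplus.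

I lay this one ceiling, read from teal at 46 °C, beside the four flasks as a yardstick, though their stretch may shift with temperature. Teal, at 46 °C and with less reagent, had 6.9% substrate left after 3.00 min, while blue, at 21 °C, still had 34.2% after 8.00 min. My own reckoning stops there: the hottest flask should come closest.

The forecast names midnight, with 6.5% for noon, 15.5% for dusk, 26% for spring and 34% for midnight, which it calls “approaching the reagent-limited ceiling of about 38%”.

The flasks give 4.60% in noon, 13.2% in dusk, 25.0% in spring and 33.9% in midnight, so midnight holds the most, and the forecast held.

    substrate + reagent → mono adduct + by-product (k = 0.0720 L mol⁻¹ s⁻¹, Ea = 43.0 kJ mol⁻¹)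
    reagent + mono adduct → bis adduct + by-product (k = 0.00920 L mol⁻¹ s⁻¹, Ea = 64.0 kJ mol⁻¹)
    substrate + mono adduct → side product (k = 0.0130 L mol⁻¹ s⁻¹, Ea = 61.0 kJ mol⁻¹)
    (constants at 40 °C)

The stretch is the third step, which joins substrate to mono adduct without reagent. Midnight stands at 89.2% of the ceiling, with 1.35% of its reagent, the limiting reagent of the second step, left at 8.00 min. The using up of reagent is a part of why it stops there: with reagent held at its charge, midnight reaches 85.6%. What the temperature does to the second step is the largest single effect on the gap between midnight and noon, 29 percentage points with it and −0.85 points without it. The repeat at 30 °C, with the same charges, stands at 44.7% of the yardstick, with 17.0% bis adduct, but each side product holds two substrate, so its 20.6% side product, against midnight's 30.9%, puts its own limit lower, at the plain surplus plus half of that share, 30.3%.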